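No earlier run changes the catalyst charge, so neither factor can be read yet; it can be reckoned, and that part is a guess. The hunch that the rate simply follows the charge needs testing at fixed conversion, since the look is taken at a conversion and not at a time.

common to all: free catalyst 9.2 mM

| charge | left-handed substrate | right-handed substrate | solid reagent | remark |
|---|---|---|---|---|
| eta | 0.20 M | 0.20 M | 0.16 M | the very flask that is asked about, followed so far |
| epsilon | 0.13 M | 0.13 M | 0.16 M | run made earlier |
| flask | 0.20 M | 0.20 M | 0.160 M |  |

eta run (percent of the left-handed substrate and right-handed substrate together charged): time / min: left-handed product / % = 3.00: 0; 10.0: 0.3; 15.0: 0.1; 25.0: 0; 40.0: 0.1; 50.0: 0.3; 60.0: 0.4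

epsilon run (percent of the left-handed substrate and right-handed substrate together charged): time / h: left-handed product / % = 0.200: 0; 0.500: 0; 1.00: 0.5; 1.50: 0.8; 2.00: 1.0; 3.00: 3.0; 4.00: 4.3

(standard deviation of a reading: 0.3 percentage points)

- free catalyst is single-handed; left-handed substrate and right-handed substrate are mirror images of each other, charged as a racemate, each of them at the stated concentration
- solid reagent is a solid; its amount is given per volume of the solution
- what was read earlier has a scatter of 0.3 percentage points, one standard deviation
- what may be going on: solid reagent <-> partner; free catalyst + right-handed substrate <-> catalyst intermediate B; free catalyst + left-handed substrate <-> catalyst intermediate A; partner + catalyst intermediate A -> free catalyst + left-handed product; free catalyst -> spent catalyst; partner + catalyst intermediate B -> free catalyst + right-handed product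
- at the start none of the solid reagent is in solution
- no earlier run changes the charge of free catalyst; that part of a forecast is a guess

1. factor on the rate of making left-handed product when 10% of the left-handed substrate and right-handed substrate together are converted if free catalyst is charged twice over
2. factor on the rate when 10% of the left-handed substrate and right-handed substrate together are converted if free catalyst is charged at 1.0 mM instead

1. In the epsilon run, left-handed product goes from 1.0% at 2.00 h to 4.3% at 4.00 h: a reading of a factor 4.30 in product for a factor 2.00 in time, each reading with a scatter of 0.3 percentage points.
2. Product growing with time squared means a rate growing in step with time, as [partner] climbs. Integrated, with the bound share of the catalyst taken as steady and [partner] as climbing evenly, conversion follows catalyst charge times time squared.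
3. So at 1.0 mM the time to 10% conversion is reckoned to grow by a factor 3.03. This is the stretch, the square root of the old charge over the new.
4. The rate at that conversion follows the charge times the stretch: 0.329 at 1.0 mM, and 1.41 for a doubled charge.
5. The forecast, on the ground that “the rate grows about linearly with time”, gives 1.4 and 0.33.

The flask gives 1.38 for the doubled charge and 0.147 at 1.0 mM, so the forecast for 1.0 mM stands higher by a factor 2.24.

    solid reagent ⇌ partner, rate k1*(cs1 - [partner]) while solid is left; crystals form when [partner] > cs1 (solubility = 0.120 M, k = 0.483 h⁻¹)
    free catalyst + right-handed substrate ⇌ catalyst intermediate B (K = 20.0 M⁻¹, k = 6950 M⁻¹ h⁻¹)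
    free catalyst + left-handed substrate ⇌ catalyst intermediate A (K = 1.20 M⁻¹, k = 3690 M⁻¹ h⁻¹)
    partner + catalyst intermediate A → free catalyst + left-handed product (k = 129 M⁻¹ h⁻¹)
    free catalyst → spent catalyst (k = 0.136 h⁻¹)
    partner + catalyst intermediate B → free catalyst + right-handed product (k = 42.3 M⁻¹ h⁻¹)

In the flask at 9.2 mM, 10% conversion comes at 2.47 h, and the stretch of 0.707 for a doubled charge puts that at an estimated 1.75 h, inside the span from 0.500 h to 2.50 h in which [partner] in the flask at 9.2 mM climbs from 0.0237 M to 0.0620 M. The stretch for 1.0 mM gives an estimated 7.48 h, later than 5.00 h, when the flask at 9.2 mM holds [partner] at 0.0725 M and solid reagent at 1.20% of its charge.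

The runs were generated by integration with constants of no real substance; the scatter is artificial.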